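The runs are simulated for substances that don't exist, noise included.

You don't need the rate constants to bracket the product's excess. Free catalyst and partner, dissolved from the gas, turn each substrate into its product, while racemization catalyst swaps the two substrates.

| setting | ochre | green | flask |
|---|---|---|---|
| left-handed substrate | 0.10 M | 0.10 M | 0.10 M |
| right-handed substrate | 0.10 M | 0.10 M | 0.10 M |
| gas | 7.3 mM (held) | 7.3 mM (held) | 7.3 mM (held) |
| free catalyst | 7 mM | 11 mM | 5.0 mM |
| racemization catalyst | 0.25 mM | 0.25 mM | 0.25 mM |
| remark | run made earlier | run made earlier |  |
| time |  |  | 2.0 min |

| run | time / s | left-handed product / % | right-handed product / % |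
|---|---|---|---|
| ochre | 10.0 | 4.3 | 1.7 |
| ochre | 20.0 | 11.1 | 3.4 |
| ochre | 30.0 | 14.0 | 4.3 |
| ochre | 40.0 | 15.8 | 8.7 |
| ochre | 50.0 | 20.9 | 9.9 |
| ochre | 60.0 | 24.9 | 10.2 |
| ochre | 80.0 | 34.0 | 16.5 |
| green | 10.0 | 5.3 | 1.8 |
| green | 12.0 | 6.1 | 3.4 |
| green | 20.0 | 10.0 | 5.0 |
| green | 30.0 | 15.2 | 9.7 |
| green | 50.0 | 26.2 | 13.7 |
| green | 80.0 | 39.3 | 19.8 |

(standard deviation of a reading: 1 percentage point)

- free catalyst is single-handed; left-handed substrate and right-handed substrate are mirror images of each other, charged as a racemate, each of them at the stated concentration
- at the start none of partner is dissolved
- the analysis behind the earlier runs scatters by 1 percentage point, standard deviation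
- what may be going on: gas <-> partner; partner -> decomposed reagent; partner + free catalyst + left-handed substrate -> free catalyst + left-handed product; free catalyst -> spent catalyst; partner + free catalyst + right-handed substrate -> free catalyst + right-handed product; left-handed substrate + racemization catalyst <-> right-handed substrate + racemization catalyst
- an excess is below zero if the other one leads

- left-handed product and right-handed product together, in percent of the left-handed substrate and right-handed substrate charged together, at 2.0 min
- excess of left-handed product over right-handed product in the product at 2.0 min
- whether the exchange between left-handed substrate and right-handed substrate keeps pace with the reaction: how far the product's excess at 2.0 min gets from its value without exchange to its value with instant exchange (above 80% keeps pace, below 20% hardly takes part, else lags behind)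

From above: with instant exchange the substrates stay level, so the excess stays where it began. The first 3 rows of both runs, pooled, read 44.3%, which means a selectivity factor of 2.59.

From below: without exchange, the two loss rates stand in the ratio of that factor times the ratio of the substrates. Integrated, the logarithm of the left-handed fraction remaining equals the factor times the logarithm of the right-handed fraction remaining. With 36.3% of the right-handed substrate used, as the last rows read when pooled, this gives 31.0%.

To tighten it, those last rows, pooled, read 33.8%, give or take 2 points. Taking the flask to land near their product, I commit to 31.0% to 39.0%, the upper edge midway between that reading and the top. Both edges rest on the first rows and carry their scatter, so I leave the pace unjudged.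

One quantity carries on. If a racemate's substrates stay level, exchange must move half the gap between the products from right-handed to left-handed substrate. Per point of product, the excess read from the last rows gives this carrying share, 16.9%.

The forecast gives 55%, 32% and "hardly takes part": “Racemization appears minor, though the scatter is large”.

The flask gives 57.7% of product at an excess of 37.1%, and the exchange is judged "keeps pace", at 98% of the way to the instant-exchange value.

    gas ⇌ partner, rate k1*(csat - [partner]) (kL = 0.350 s⁻¹)
    partner → decomposed reagent (k = 0.00170 s⁻¹)
    partner + free catalyst + left-handed substrate → free catalyst + left-handed product (k = 460 M⁻² s⁻¹)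
    free catalyst → spent catalyst (k = 4.40 × 10⁻⁴ s⁻¹)
    partner + free catalyst + right-handed substrate → free catalyst + right-handed product (k = 210 M⁻² s⁻¹)
    left-handed substrate + racemization catalyst ⇌ right-handed substrate + racemization catalyst, rate k6*[racemization catalyst]*[left-handed substrate] forward; the back reaction follows from the equilibrium constant (k = 2000 M⁻¹ s⁻¹)

The carrying share asks 9.75% of this flask, and its net turnover from right-handed to left-handed substrate stands at 10.6%. In a neighbour flask charged with 0.013 M of free catalyst, product reaches 81.2%, so the share asks 13.7%, and its substrates stand at 9.34% and 9.49%.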